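Its constants come from no measurement; the rest is arithmetic.

At early times each flask shares out its enzyme among three forms, and complex A is the form that makes target.

    starting material + enzyme ⇌ complex A (K1 = 1500 M⁻¹, k1 = 7.1 × 10⁷ M⁻¹ s⁻¹)
    complex A → enzyme + target (k2 = 140 s⁻¹)
    second substrate + enzyme ⇌ complex B (K3 = 2200 M⁻¹, k3 = 3.8 × 10⁷ M⁻¹ s⁻¹)
    complex B → enzyme + second product (k4 = 260 s⁻¹)
    crystals ⇌ target, rate k5*(cs5 - [target]) while solid is left; crystals form when [target] > cs5 (cs5 = 0.014 mM, k5 = 0.096 s⁻¹)

| flask | starting material | second substrate | enzyme | time |
|---|---|---|---|---|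
| grey | 5.0 × 10⁻⁴ M | 1.00 mM | 0.080 µM | 80 s |
| violet | 5.0 × 10⁻⁴ M | 3.00 mM | 0.080 µM | 80 s |
| amber | 5.0 × 10⁻⁴ M | 10.0 mM | 0.080 µM | 80 s |

- what is said of target includes crystals
- crystals is a solid; its amount is given per volume of the solution
- the concentration of target that is asked is that of its free form alone
- "hardly changes" means that all values lie within two and a half points (for a concentration: within two and a half percent of the largest)
- run time (grey): 80 s

1. [target] (only what is free in solution) at the end for grey, violet, amber, in this order
2. the shape of the row from first to last (falls, then rises / rises all the way / rises, then falls / falls all the way / hardly changes)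

This reckoning by hand comes first. Complex A falls apart at 47300 s⁻¹ but turns over at 140 s⁻¹, and complex B falls apart at 17300 s⁻¹ but turns over at 260 s⁻¹, so binding stands at equilibrium. Enzyme, complex A and complex B therefore stand as 1 to a to b, where a is 0.750 at the charge and b is 2.20, 6.60 and 22.0 in grey, violet and amber. Freezing these terms gives complex A shares of 19.0%, 8.98% and 3.16%.

Solubility is 2.80% of the starting-material charge. By its frozen share, amber is estimated to reach it after 39.6 s, which leaves 3.88 relaxation times of 10.4 s. Free target then stands above solubility by its making rate over 0.096 s⁻¹. That excess, taken for the whole catalyst charge as complex A and counted against the starting-material charge, is the full-load excess, 23.3%. While crystals stand, free target is estimated as solubility plus this excess times the share. The frozen row is 3.62 × 10⁻⁵ M, 2.45 × 10⁻⁵ M and 1.77 × 10⁻⁵ M, and it falls.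

The weak link is the frozen second substrate. At its frozen rate, grey loses 92.7% of its second substrate, so that flask needs reforging. The run's turnover count for second substrate is 3.66. Dividing it by the three-term sum gives a first exponential decay, and repeating this with b at its mean over the run leaves fractions 32.8%, 60.1% and 84.8%. Starting material follows as that fraction raised to the selectivity factor, 0.367. The reforged complex A shares at the end are 22.4%, 11.1% and 3.47%. The reforged row is 0.0402 mM, 0.0270 mM and 0.0180 mM, so my reckoned shape is: falls all the way.

The forecast gives 4.000 × 10⁻⁵ M, 2.700 × 10⁻⁵ M and 1.800 × 10⁻⁵ M, and its shape is falls all the way. On its grounds, target “sits at a crystallisation quasi-steady state”. Its first value is higher than the frozen one and lies near the reforged one.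

The flasks end at 4.00 × 10⁻⁵ M, 2.68 × 10⁻⁵ M and 1.80 × 10⁻⁵ M, so the row falls all the way. At 80.0 s, grey holds 22.5% of its catalyst as complex A, and solubility plus the full-load excess times that share gives 4.02 × 10⁻⁵ M. Amber holds 3.50% as complex A at 80.0 s, and the same sum gives 1.81 × 10⁻⁵ M.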